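**Retrosynthetic overview**
1. Target 44 ⇐ reductive C–S cleavage of epoxy sulfone 43 ⇐ C12–C13 bond between lithiated left allylic sulfone 40 and right epoxy triflate 41.
2. The only ring, the oxirane, is made on the right half (17 → 18, Sharpless epoxidation) before the union; no other ring is formed.
3. Both (E)-trisubstituted alkenes ⇐ terminal alkynes 14 and 35 by Zr-catalysed methylalumination/hydroxymethylation.
4. Both halves ⇐ one Weinreb amide 7 (Grignard acylation, then methylenation); 7 ⇐ key C–C bond (C8–C9 = C16–C17) by auxiliary-controlled Michael addition of propionimide 1 to tert-butyl acrylate 2, which sets C7 and C18.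
5. C1–C5 bromide 29 ⇐ Evans alkylation of the enantiomeric imide 19 with tert-butyl bromoacetate (sets C3).

Locants used in the text: backbone C1 (=CH2 of the isopropenyl end) to C24 (prenyl end), oxirane at C14–C15; the target is 3S,7R,10E,14R,15R,18R.
Assumption: only species deliberately pre-formed in the flask (enolates, organomagnesium/lithium/aluminium species, acyl imidazoles) are numbered as non-isolated intermediates; fleeting mechanistic intermediates of a single reagent addition are not.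

**Common building block**

Step 1
Reactants: 1 (4S)-4-benzyl-3-propanoyl-1,3-oxazolidin-2-one; 2 tert-butyl prop-2-enoate
Product: 4 tert-butyl (4R)-5-[(4S)-4-benzyl-2-oxo-1,3-oxazolidin-3-yl]-4-methyl-5-oxopentanoate, via chlorotitanium Z-enolate 3 (not isolated)
Conditions: TiCl4/Ti(Oi-Pr)4 3:1 [gives TiCl3(Oi-Pr)], i-Pr2NEt, CH2Cl2, 0 °C; then 2, 0 °C → rt; aq NH4Cl
Reagents that add atoms: none
Why: Evans asymmetric Michael addition: the chelated (Z)-titanium enolate adds to the acrylate on the face away from the benzyl group, forming the C–C bond and the (R)-methyl centre (expected dr ≥ 95:5) that becomes both C7 and C18.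

Step 2
Reactants: 4
Product: 5 (2R)-5-tert-butoxy-2-methyl-5-oxopentanoic acid
Conditions: LiOH, 30% H2O2, THF/H2O, 0 °C; Na2SO3; 1 M HCl, 0 °C
Reagents that add atoms: hydrogen peroxide, OO
Why: Lithium hydroperoxide hydrolysis attacks only the exocyclic imide carbonyl, so the auxiliary is released without epimerisation and the tert-butyl ester survives.

Step 3
Reactants: 5
Product: 7 tert-butyl (4R)-5-[methoxy(methyl)amino]-4-methyl-5-oxopentanoate, via acyl imidazole 6 (not isolated)
Conditions: CDI, CH2Cl2, rt; then MeNH(OMe)·HCl, rt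
Reagents that add atoms: N,O-dimethylhydroxylamine hydrochloride, CNOC.Cl
Why: Acyl-imidazole amidation gives the Weinreb amide under near-neutral conditions that do not racemise the α-methyl centre.

**Right half (C13–C24)**

Step 4
Reactants: 7; 8 5-bromo-2-methylpent-2-ene
Product: 10 tert-butyl (4R)-4,9-dimethyl-5-oxodec-8-enoate, via homoprenylmagnesium bromide 9 (not isolated)
Conditions: 8, Mg, THF; add to 7, THF, −20 → 0 °C; aq NH4Cl
Reagents that add atoms: none
Why: Weinreb ketone synthesis: the Grignard adds once to the amide (stable magnesium chelate) and leaves the hindered tert-butyl ester alone.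

Step 5
Reactants: 10
Product: 11 tert-butyl (4R)-4,9-dimethyl-5-methylidenedec-8-enoate
Conditions: Tebbe reagent, pyridine (cat.), THF/toluene, −40 → 0 °C; aq NaOH
Reagents that add atoms: Tebbe reagent, C[Al-]1(C)C[Ti]([Cl+]1)(C1C=CC=C1)C1C=CC=C1
Why: Tebbe methylenation is non-basic, so the epimerisable α-methyl ketone becomes the 1,1-disubstituted alkene without loss of configuration and faster than the tert-butyl ester reacts.

Step 6
Reactants: 11
Product: 12 (4R)-4,9-dimethyl-5-methylidenedec-8-en-1-ol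
Conditions: LiAlH4, Et2O, 0 °C → rt; Fieser work-up
Reagents that add atoms: none
Why: Hydride reduction of the ester to the primary alcohol; isolated alkenes are inert to LiAlH4.

Step 7
Reactants: 12
Product: 13 (4R)-4,9-dimethyl-5-methylidenedec-8-enal
Conditions: Dess–Martin periodinane, CH2Cl2, rt
Reagents that add atoms: none
Why: Dess–Martin oxidation stops at the aldehyde and tolerates the alkenes; the stereocentre is γ to the carbonyl and cannot epimerise.

Step 8
Reactants: 13
Product: 14 (5R)-5,10-dimethyl-6-methylideneundec-9-en-1-yne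
Conditions: dimethyl (1-diazo-2-oxopropyl)phosphonate, K2CO3, MeOH, 0 °C → rt
Reagents that add atoms: dimethyl (1-diazo-2-oxopropyl)phosphonate, COP(=O)(OC)C(=[N+]=[N-])C(C)=O
Why: Seyferth–Gilbert homologation (Ohira–Bestmann variant) converts the aldehyde into the terminal alkyne under mild base.

Step 9
Reactants: 14
Product: 17 (2E,6R)-3,6,11-trimethyl-7-methylidenedodeca-2,10-dien-1-ol, via alkenylalane 15 (not isolated), via lithium alkenylaluminate 16 (not isolated)
Conditions: Me3Al, Cp2ZrCl2 (cat.), CH2Cl2, 0 °C → rt; volatiles removed; n-BuLi, THF/hexane, −78 °C; (CH2O)n, rt; aq NH4Cl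
Reagents that add atoms: trimethylaluminium, C[Al](C)C; paraformaldehyde (as formaldehyde), C=O
Why: Negishi Zr-catalysed methylalumination adds Me and Al syn and regioselectively across the alkyne (E > 98%), and the alanate is hydroxymethylated with retention; 1,1-di- and trisubstituted alkenes do not carbometalate, so the C14=C15 geometry is fixed here.

Step 10
Reactants: 17
Product: 18 [(2R,3R)-3-methyl-3-[(3R)-3,8-dimethyl-4-methylidenenon-7-en-1-yl]oxiran-2-yl]methanol
Conditions: Ti(Oi-Pr)4 (10 mol %), D-(−)-diethyl tartrate (12 mol %), t-BuOOH, 4 Å MS, CH2Cl2, −20 °C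
Reagents that add atoms: tert-butyl hydroperoxide, CC(C)(C)OO
Why: Sharpless asymmetric epoxidation is hydroxyl-directed, so only the allylic alkene reacts, and D-(−)-tartrate gives the (2R,3R)-epoxide (mirror of the L-(+)-tartrate/geraniol (2S,3S) result), which sets C14 and C15.

**Left end (C1–C5)**

Step 11
Reactants: 19 (4R)-4-benzyl-3-propanoyl-1,3-oxazolidin-2-one; 20 tert-butyl bromoacetate
Product: 22 tert-butyl (3S)-4-[(4R)-4-benzyl-2-oxo-1,3-oxazolidin-3-yl]-3-methyl-4-oxobutanoate, via sodium Z-enolate 21 (not isolated)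
Conditions: NaHMDS, THF, −78 °C; then 20, −78 → −20 °C
Reagents that add atoms: none
Why: Evans enolate alkylation: the chelated sodium (Z)-enolate is alkylated anti to the benzyl group, setting the (S)-methyl centre that becomes C3.

Step 12
Reactants: 22
Product: 23 (2S)-4-tert-butoxy-2-methyl-4-oxobutanoic acid
Conditions: LiOH, 30% H2O2, THF/H2O, 0 °C; Na2SO3; 1 M HCl, 0 °C
Reagents that add atoms: hydrogen peroxide, OO
Why: Lithium hydroperoxide hydrolysis removes the auxiliary regioselectively without epimerisation or ester cleavage.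

Step 13
Reactants: 23
Product: 25 tert-butyl (3S)-4-[methoxy(methyl)amino]-3-methyl-4-oxobutanoate, via acyl imidazole 24 (not isolated)
Conditions: CDI, CH2Cl2, rt; then MeNH(OMe)·HCl, rt
Reagents that add atoms: N,O-dimethylhydroxylamine hydrochloride, CNOC.Cl
Why: Acyl-imidazole amidation to the Weinreb amide without racemisation.

Step 14
Reactants: 25
Product: 26 tert-butyl (3S)-3-methyl-4-oxopentanoate
Conditions: MeMgBr, THF, −20 → 0 °C; cold aq NH4Cl
Reagents that add atoms: methylmagnesium bromide, C[Mg]Br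
Why: Weinreb ketone synthesis: the chelated tetrahedral adduct prevents over-addition and the ketone is only freed on cold work-up, so the α-centre is not exposed to base.

Step 15
Reactants: 26
Product: 27 tert-butyl (3S)-3,4-dimethylpent-4-enoate
Conditions: Tebbe reagent, pyridine (cat.), THF/toluene, −40 → 0 °C; aq NaOH
Reagents that add atoms: Tebbe reagent, C[Al-]1(C)C[Ti]([Cl+]1)(C1C=CC=C1)C1C=CC=C1
Why: Non-basic Tebbe methylenation makes the isopropenyl group without epimerising the adjacent stereocentre.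

Step 16
Reactants: 27
Product: 28 (3S)-3,4-dimethylpent-4-en-1-ol
Conditions: LiAlH4, Et2O, 0 °C; Fieser work-up; careful concentration (volatile)
Reagents that add atoms: none
Why: Hydride reduction of the ester to the primary alcohol.

Step 17
Reactants: 28
Product: 29 (3S)-5-bromo-2,3-dimethylpent-1-ene
Conditions: PPh3, NBS, CH2Cl2, −20 → 0 °C; pentane trituration
Reagents that add atoms: N-bromosuccinimide, O=C1CCC(=O)N1Br
Why: Appel-type bromination under neutral conditions gives the primary bromide with only solid by-products, which suits this volatile product.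

**Left half (C1–C12)**

Step 18
Reactants: 7; 29
Product: 31 tert-butyl (4R,8S)-4,8,9-trimethyl-5-oxodec-9-enoate, via Grignard reagent 30 (not isolated)
Conditions: 29, Mg, THF; add to 7, THF, −20 → 0 °C; aq NH4Cl
Reagents that add atoms: none
Why: Weinreb ketone synthesis joins the C1–C5 end to the C6–C10 unit by single addition, leaving the tert-butyl ester intact.

Step 19
Reactants: 31
Product: 32 tert-butyl (4R,8S)-4,8,9-trimethyl-5-methylidenedec-9-enoate
Conditions: Tebbe reagent, pyridine (cat.), THF/toluene, −40 → 0 °C; aq NaOH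
Reagents that add atoms: Tebbe reagent, C[Al-]1(C)C[Ti]([Cl+]1)(C1C=CC=C1)C1C=CC=C1
Why: Non-basic Tebbe methylenation installs the C6 methylidene without epimerising C7.

Step 20
Reactants: 32
Product: 33 (4R,8S)-4,8,9-trimethyl-5-methylidenedec-9-en-1-ol
Conditions: LiAlH4, Et2O, 0 °C → rt; Fieser work-up
Reagents that add atoms: none
Why: Hydride reduction of the ester to the primary alcohol.

Step 21
Reactants: 33
Product: 34 (4R,8S)-4,8,9-trimethyl-5-methylidenedec-9-enal
Conditions: Dess–Martin periodinane, CH2Cl2, rt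
Reagents that add atoms: none
Why: Dess–Martin oxidation to the aldehyde without touching the 1,1-disubstituted alkenes.

Step 22
Reactants: 34
Product: 35 (3S,7R)-2,3,7-trimethyl-6-methylideneundec-1-en-10-yne
Conditions: dimethyl (1-diazo-2-oxopropyl)phosphonate, K2CO3, MeOH, 0 °C → rt
Reagents that add atoms: dimethyl (1-diazo-2-oxopropyl)phosphonate, COP(=O)(OC)C(=[N+]=[N-])C(C)=O
Why: Seyferth–Gilbert homologation (Ohira–Bestmann variant) gives the terminal alkyne.

Step 23
Reactants: 35
Product: 38 (2E,6R,10S)-3,6,10,11-tetramethyl-7-methylidenedodeca-2,11-dien-1-ol, via alkenylalane 36 (not isolated), via lithium alkenylaluminate 37 (not isolated)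
Conditions: Me3Al, Cp2ZrCl2 (cat.), CH2Cl2, 0 °C → rt; volatiles removed; n-BuLi, THF/hexane, −78 °C; (CH2O)n, rt; aq NH4Cl
Reagents that add atoms: trimethylaluminium, C[Al](C)C; paraformaldehyde (as formaldehyde), C=O
Why: Negishi Zr-catalysed syn-methylalumination followed by hydroxymethylation of the alanate sets the 10E alkene (E > 98%).

Step 24
Reactants: 38
Product: 39 (3S,7R,10E)-12-bromo-2,3,7,10-tetramethyl-6-methylidenedodeca-1,10-diene
Conditions: CBr4, PPh3, CH2Cl2, 0 °C
Reagents that add atoms: carbon tetrabromide, BrC(Br)(Br)Br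
Why: Appel bromination converts the primary allylic alcohol by SN2 without allylic transposition or E/Z change.

Step 25
Reactants: 39
Product: 40 {[(2E,6R,10S)-3,6,10,11-tetramethyl-7-methylidenedodeca-2,11-dien-1-yl]sulfonyl}benzene
Conditions: PhSO2Na, DMF, rt
Reagents that add atoms: sodium benzenesulfinate, [Na+].[O-]S(=O)c1ccccc1
Why: SN2 S-alkylation of sulfinate by the primary allylic bromide gives the allylic sulfone.

**Union and end game**

Step 26
Reactants: 18
Product: 41 [(2R,3R)-3-methyl-3-[(3R)-3,8-dimethyl-4-methylidenenon-7-en-1-yl]oxiran-2-yl]methyl trifluoromethanesulfonate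
Conditions: Tf2O, 2,6-lutidine, CH2Cl2, −78 °C; cold work-up, used at once
Reagents that add atoms: trifluoromethanesulfonic anhydride, O=S(=O)(OS(=O)(=O)C(F)(F)F)C(F)(F)F
Why: O-Sulfonylation at −78 °C with a hindered base activates the primary alcohol without opening the epoxide.

Step 27
Reactants: 40; 41
Product: 43 (2R,3R)-2-methyl-2-[(3R)-3,8-dimethyl-4-methylidenenon-7-en-1-yl]-3-[(3E,7R,11S)-2-(benzenesulfonyl)-4,7,11,12-tetramethyl-8-methylidenetrideca-3,12-dien-1-yl]oxirane (both epimers at the sulfone carbon), via lithiated sulfone 42 (not isolated)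
Conditions: 40, n-BuLi, THF/DMPU, −78 °C; cannulate into 41 (1.2 equiv), THF, −78 °C; AcOH quench at −78 °C
Reagents that add atoms: none
Why: Alkylation of a sulfone-stabilised allyl anion (Julia/Biellmann-type coupling): α-selective SN2 at the primary triflate is far faster at −78 °C than attack on the trisubstituted epoxide and forms the C12–C13 bond.

Step 28
Reactants: 43
Product: 44 (2R,3R)-2-methyl-2-[(3R)-3,8-dimethyl-4-methylidenenon-7-en-1-yl]-3-[(3E,7R,11S)-4,7,11,12-tetramethyl-8-methylidenetrideca-3,12-dien-1-yl]oxirane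
Conditions: PdCl2(dppp) (10 mol %), LiBHEt3, THF, −10 → 0 °C, short reaction time
Reagents that add atoms: none
Why: Pd-catalysed reductive desulfonylation: hydride attacks the π-allyl palladium at its less substituted end, so the 10E alkene keeps its position and geometry, and brief cold exposure spares the hindered trisubstituted epoxide.

**Compound list**
1 | (4S)-4-benzyl-3-propanoyl-1,3-oxazolidin-2-one | CCC(=O)N1[C@@H](Cc2ccccc2)COC1=O | starting material
2 | tert-butyl prop-2-enoate (tert-butyl acrylate) | C=CC(=O)OC(C)(C)C | starting material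
3 | dichloro(propan-2-olato)titanium (Z)-enolate of 1 (not isolated) | C/C=C(\O[Ti](Cl)(Cl)OC(C)C)N1[C@@H](Cc2ccccc2)COC1=O | intermediate
4 | tert-butyl (4R)-5-[(4S)-4-benzyl-2-oxo-1,3-oxazolidin-3-yl]-4-methyl-5-oxopentanoate | CC(C)(C)OC(=O)CC[C@@H](C)C(=O)N1[C@@H](Cc2ccccc2)COC1=O | intermediate
5 | (2R)-5-tert-butoxy-2-methyl-5-oxopentanoic acid | CC(C)(C)OC(=O)CC[C@@H](C)C(=O)O | intermediate
6 | tert-butyl (4R)-5-(1H-imidazol-1-yl)-4-methyl-5-oxopentanoate (not isolated) | CC(C)(C)OC(=O)CC[C@@H](C)C(=O)n1ccnc1 | intermediate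
7 | tert-butyl (4R)-5-[methoxy(methyl)amino]-4-methyl-5-oxopentanoate | CC(C)(C)OC(=O)CC[C@@H](C)C(=O)N(C)OC | intermediate
8 | 5-bromo-2-methylpent-2-ene | CC(C)=CCCBr | starting material
9 | (4-methylpent-3-en-1-yl)magnesium bromide (not isolated) | CC(C)=CCC[Mg]Br | intermediate
10 | tert-butyl (4R)-4,9-dimethyl-5-oxodec-8-enoate | CC(C)=CCCC(=O)[C@H](C)CCC(=O)OC(C)(C)C | intermediate
11 | tert-butyl (4R)-4,9-dimethyl-5-methylidenedec-8-enoate | CC(C)=CCCC(=C)[C@H](C)CCC(=O)OC(C)(C)C | intermediate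
12 | (4R)-4,9-dimethyl-5-methylidenedec-8-en-1-ol | CC(C)=CCCC(=C)[C@H](C)CCCO | intermediate
13 | (4R)-4,9-dimethyl-5-methylidenedec-8-enal | CC(C)=CCCC(=C)[C@H](C)CCC=O | intermediate
14 | (5R)-5,10-dimethyl-6-methylideneundec-9-en-1-yne | C#CCC[C@@H](C)C(=C)CCC=C(C)C | intermediate
15 | dimethyl[(1E,5R)-2,5,10-trimethyl-6-methylideneundeca-1,9-dien-1-yl]alumane (not isolated) | C[Al](C)/C=C(\C)CC[C@@H](C)C(=C)CCC=C(C)C | intermediate
16 | lithium butyl(dimethyl)[(1E,5R)-2,5,10-trimethyl-6-methylideneundeca-1,9-dien-1-yl]aluminate (not isolated) | [Li+].CCCC[Al-](C)(C)/C=C(\C)CC[C@@H](C)C(=C)CCC=C(C)C | intermediate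
17 | (2E,6R)-3,6,11-trimethyl-7-methylidenedodeca-2,10-dien-1-ol | OC/C=C(\C)CC[C@@H](C)C(=C)CCC=C(C)C | intermediate
18 | [(2R,3R)-3-methyl-3-[(3R)-3,8-dimethyl-4-methylidenenon-7-en-1-yl]oxiran-2-yl]methanol | OC[C@H]1O[C@]1(C)CC[C@@H](C)C(=C)CCC=C(C)C | intermediate
19 | (4R)-4-benzyl-3-propanoyl-1,3-oxazolidin-2-one | CCC(=O)N1[C@H](Cc2ccccc2)COC1=O | starting material
20 | tert-butyl bromoacetate | BrCC(=O)OC(C)(C)C | starting material
21 | sodium (Z)-enolate of 19 (not isolated) | [Na+].C/C=C(\[O-])N1[C@H](Cc2ccccc2)COC1=O | intermediate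
22 | tert-butyl (3S)-4-[(4R)-4-benzyl-2-oxo-1,3-oxazolidin-3-yl]-3-methyl-4-oxobutanoate | CC(C)(C)OC(=O)C[C@H](C)C(=O)N1[C@H](Cc2ccccc2)COC1=O | intermediate
23 | (2S)-4-tert-butoxy-2-methyl-4-oxobutanoic acid | CC(C)(C)OC(=O)C[C@H](C)C(=O)O | intermediate
24 | tert-butyl (3S)-4-(1H-imidazol-1-yl)-3-methyl-4-oxobutanoate (not isolated) | CC(C)(C)OC(=O)C[C@H](C)C(=O)n1ccnc1 | intermediate
25 | tert-butyl (3S)-4-[methoxy(methyl)amino]-3-methyl-4-oxobutanoate | CC(C)(C)OC(=O)C[C@H](C)C(=O)N(C)OC | intermediate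
26 | tert-butyl (3S)-3-methyl-4-oxopentanoate | CC(C)(C)OC(=O)C[C@H](C)C(C)=O | intermediate
27 | tert-butyl (3S)-3,4-dimethylpent-4-enoate | CC(C)(C)OC(=O)C[C@H](C)C(C)=C | intermediate
28 | (3S)-3,4-dimethylpent-4-en-1-ol | OCC[C@H](C)C(C)=C | intermediate
29 | (3S)-5-bromo-2,3-dimethylpent-1-ene | BrCC[C@H](C)C(C)=C | intermediate
30 | [(3S)-3,4-dimethylpent-4-en-1-yl]magnesium bromide (not isolated) | Br[Mg]CC[C@H](C)C(C)=C | intermediate
31 | tert-butyl (4R,8S)-4,8,9-trimethyl-5-oxodec-9-enoate | C=C(C)[C@@H](C)CCC(=O)[C@H](C)CCC(=O)OC(C)(C)C | intermediate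
32 | tert-butyl (4R,8S)-4,8,9-trimethyl-5-methylidenedec-9-enoate | C=C(C)[C@@H](C)CCC(=C)[C@H](C)CCC(=O)OC(C)(C)C | intermediate
33 | (4R,8S)-4,8,9-trimethyl-5-methylidenedec-9-en-1-ol | C=C(C)[C@@H](C)CCC(=C)[C@H](C)CCCO | intermediate
34 | (4R,8S)-4,8,9-trimethyl-5-methylidenedec-9-enal | C=C(C)[C@@H](C)CCC(=C)[C@H](C)CCC=O | intermediate
35 | (3S,7R)-2,3,7-trimethyl-6-methylideneundec-1-en-10-yne | C=C(C)[C@@H](C)CCC(=C)[C@H](C)CCC#C | intermediate
36 | dimethyl[(1E,5R,9S)-2,5,9,10-tetramethyl-6-methylideneundeca-1,10-dien-1-yl]alumane (not isolated) | C=C(C)[C@@H](C)CCC(=C)[C@H](C)CC/C(C)=C/[Al](C)C | intermediate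
37 | lithium butyl(dimethyl)[(1E,5R,9S)-2,5,9,10-tetramethyl-6-methylideneundeca-1,10-dien-1-yl]aluminate (not isolated) | [Li+].C=C(C)[C@@H](C)CCC(=C)[C@H](C)CC/C(C)=C/[Al-](C)(C)CCCC | intermediate
38 | (2E,6R,10S)-3,6,10,11-tetramethyl-7-methylidenedodeca-2,11-dien-1-ol | C=C(C)[C@@H](C)CCC(=C)[C@H](C)CC/C(C)=C/CO | intermediate
39 | (3S,7R,10E)-12-bromo-2,3,7,10-tetramethyl-6-methylidenedodeca-1,10-diene | C=C(C)[C@@H](C)CCC(=C)[C@H](C)CC/C(C)=C/CBr | intermediate
40 | {[(2E,6R,10S)-3,6,10,11-tetramethyl-7-methylidenedodeca-2,11-dien-1-yl]sulfonyl}benzene | C=C(C)[C@@H](C)CCC(=C)[C@H](C)CC/C(C)=C/CS(=O)(=O)c1ccccc1 | intermediate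
41 | [(2R,3R)-3-methyl-3-[(3R)-3,8-dimethyl-4-methylidenenon-7-en-1-yl]oxiran-2-yl]methyl trifluoromethanesulfonate | O=S(=O)(OC[C@H]1O[C@]1(C)CC[C@@H](C)C(=C)CCC=C(C)C)C(F)(F)F | intermediate
42 | α-lithio derivative of sulfone 40 (not isolated) | C=C(C)[C@@H](C)CCC(=C)[C@H](C)CC/C(C)=C/C([Li])S(=O)(=O)c1ccccc1 | intermediate
43 | (2R,3R)-2-methyl-2-[(3R)-3,8-dimethyl-4-methylidenenon-7-en-1-yl]-3-[(3E,7R,11S)-2-(benzenesulfonyl)-4,7,11,12-tetramethyl-8-methylidenetrideca-3,12-dien-1-yl]oxirane (both epimers at the sulfone carbon) | C=C(C)[C@@H](C)CCC(=C)[C@H](C)CC/C(C)=C/C(S(=O)(=O)c1ccccc1)C[C@H]1O[C@]1(C)CC[C@@H](C)C(=C)CCC=C(C)C | intermediate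
44 | (2R,3R)-2-methyl-2-[(3R)-3,8-dimethyl-4-methylidenenon-7-en-1-yl]-3-[(3E,7R,11S)-4,7,11,12-tetramethyl-8-methylidenetrideca-3,12-dien-1-yl]oxirane (CNP0279512.1) | C=C(CC[C@H](C)C(=C)C)[C@H](C)CC/C(C)=C/CC[C@H]1O[C@]1(C)CC[C@@H](C)C(=C)CCC=C(C)C | target

**Totals**
Total step count: 28.
Longest linear sequence: 17 steps (11–17, 18–25, 27, 28).

**Three steps most likely to fail**

Step 27 (sulfone anion plus epoxy triflate: the triflate is labile, and the product anion can cyclise onto the epoxide). The fallback sets out from 18 (with 40) and comes back at 43; it makes the C12–C13 bond by epoxide opening instead of triflate displacement. Epoxy alcohol 18 is treated with PhSH/NaOH in t-BuOH/H2O (Payne rearrangement, thiolate opening at C13) to give (2R,3R,6R)-3,6,11-trimethyl-7-methylidene-1-(phenylsulfanyl)dodec-10-ene-2,3-diol F1. S-Methylation with Me3OBF4 gives the sulfonium salt F2, and NaH closes it to the terminal epoxide (2R,5R)-5,10-dimethyl-6-methylidene-2-[(2S)-oxiran-2-yl]undec-9-en-2-ol F3. After deprotonation of its tertiary OH, F3 is opened at the CH2 terminus by lithiated sulfone 42 (THF/DMPU, −78 → 0 °C) to give the 14S,15R-dihydroxy sulfone F4. MsCl/pyridine mesylates only the secondary hydroxyl to give the mesylate F5, and K2CO3/MeOH closes the oxirane with inversion at C14 to give 43.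

Step 28 (LiBHEt3 may reduce the epoxide). The fallback sets out from 18 and 40 and comes back at 44; it removes the sulfone before the oxirane exists. The dihydroxy sulfone F4 is made through the thioether diol F1, the sulfonium salt F2 and the terminal epoxide F3 as above. F4 is desulfonylated with PdCl2(dppp)/excess LiBHEt3 to the (14S,15R)-diol F6, which is mesylated at the secondary hydroxyl to give the mesylate F7 and closed with K2CO3/MeOH (inversion at C14) to give 44.

Step 9 (carboalumination/hydroxymethylation: moisture-sensitive, and alkenyl transfer to formaldehyde can be incomplete). The fallback sets out from 13 and comes back at 17; it builds the E-alkene by stereospecific enol phosphate substitution. Aldehyde 13 is homologated with ethyl diazoacetate/SnCl2 (Roskamp) to ethyl (6R)-6,11-dimethyl-7-methylidene-3-oxododec-10-enoate F8. NaH/ClP(O)(OEt)2 gives the (Z)-enol phosphate F9, Me2CuLi (−78 °C) replaces phosphate by methyl with retention to give ethyl (2E,6R)-3,6,11-trimethyl-7-methylidenedodeca-2,10-dienoate F10, and DIBAL-H reduces F10 to 17.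

**Further compounds**
F1 | step 27 | (2R,3R,6R)-3,6,11-trimethyl-7-methylidene-1-(phenylsulfanyl)dodec-10-ene-2,3-diol | c1ccccc1SC[C@H](O)[C@](C)(O)CC[C@@H](C)C(=C)CCC=C(C)C
F2 | step 27 | [(2R,3R,6R)-2,3-dihydroxy-3,6,11-trimethyl-7-methylidenedodec-10-en-1-yl](methyl)phenylsulfonium tetrafluoroborate | C[S+](c1ccccc1)C[C@H](O)[C@](C)(O)CC[C@@H](C)C(=C)CCC=C(C)C.F[B-](F)(F)F
F3 | step 27 | (2R,5R)-5,10-dimethyl-6-methylidene-2-[(2S)-oxiran-2-yl]undec-9-en-2-ol | C1O[C@@H]1[C@](C)(O)CC[C@@H](C)C(=C)CCC=C(C)C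
F4 | step 27 | (3S,7R,10E,14S,15R,18R)-12-(benzenesulfonyl)-2,3,7,10,15,18,23-heptamethyl-6,19-dimethylidenetetracosa-1,10,22-triene-14,15-diol (target locants; both C12 epimers) | C=C(C)[C@@H](C)CCC(=C)[C@H](C)CC/C(C)=C/C(S(=O)(=O)c1ccccc1)C[C@H](O)[C@](C)(O)CC[C@@H](C)C(=C)CCC=C(C)C
F5 | step 27 | 14-O-methanesulfonate of F4 | C=C(C)[C@@H](C)CCC(=C)[C@H](C)CC/C(C)=C/C(S(=O)(=O)c1ccccc1)C[C@H](OS(C)(=O)=O)[C@](C)(O)CC[C@@H](C)C(=C)CCC=C(C)C
F6 | step 28 | (3S,7R,10E,14S,15R,18R)-2,3,7,10,15,18,23-heptamethyl-6,19-dimethylidenetetracosa-1,10,22-triene-14,15-diol (target locants) | C=C(C)[C@@H](C)CCC(=C)[C@H](C)CC/C(C)=C/CC[C@H](O)[C@](C)(O)CC[C@@H](C)C(=C)CCC=C(C)C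
F7 | step 28 | 14-O-methanesulfonate of F6 | C=C(C)[C@@H](C)CCC(=C)[C@H](C)CC/C(C)=C/CC[C@H](OS(C)(=O)=O)[C@](C)(O)CC[C@@H](C)C(=C)CCC=C(C)C
F8 | step 9 | ethyl (6R)-6,11-dimethyl-7-methylidene-3-oxododec-10-enoate | CCOC(=O)CC(=O)CC[C@@H](C)C(=C)CCC=C(C)C
F9 | step 9 | ethyl (2Z,6R)-3-[(diethoxyphosphoryl)oxy]-6,11-dimethyl-7-methylidenedodeca-2,10-dienoate | CCOC(=O)/C=C(\OP(=O)(OCC)OCC)CC[C@@H](C)C(=C)CCC=C(C)C
F10 | step 9 | ethyl (2E,6R)-3,6,11-trimethyl-7-methylidenedodeca-2,10-dienoate | CCOC(=O)/C=C(\C)CC[C@@H](C)C(=C)CCC=C(C)C
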